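The flavone is cut at both bonds of the C4 carbonyl, C4a–C4 towards ring A and C4–C3 towards the C3–C2 unit. One palladium-catalysed carbonylative Sonogashira coupling then joins a ring A iodide, carbon monoxide and a ring B arylacetylene to the diaryl ynone. The step exploits the latent mirror plane of hexasubstituted ring A through C4a and C7. C6 and C8 both bear OMe, so with MOM groups on the oxygens at C5, C7 and C8a the iodide is symmetric and either ortho oxygen can later close ring C at C2. Ring B carries benzyl ethers, which keep its C2' oxygen masked while ring C forms.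

Key step: step 9

Assumption: flavone numbering is used throughout (O1, C2, C3, C4, C4a, C5–C8, C8a; ring B C1'–C6'); the target has no stereocentre, so no stereocontrol is required.

Design points:
- Ring A is acetal-protected before any halogen enters. A free pentaoxygenated phenol is too easily oxidised for electrophilic iodination, so iodine is placed by directed lithiation at the only C–H.
- Both ring A methoxy groups come from a dibromide by copper catalysis. No blocking group or decarboxylation is needed.
- The ring B oxygens are benzyl ethers rather than acetals. A C2' hydroxyl freed together with the ring A hydroxyls would sit ortho to the alkyne and could close 5-endo on C3 to give a 2-aroylbenzofuran. After any solvent addition at C2 it could also close on C4 to give the inverted chromone.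
- Ring B is halogenated as the iodide, because an electron-rich aryl bromide is a sluggish alkynylation partner.

Step 1
Reactants: 1 phloroglucinol (benzene-1,3,5-triol)
Product: 2 1,3,5-tris(methoxymethoxy)benzene
Conditions: NaH (3.6 equiv), MOMCl (3.6 equiv), THF/DMF, 0 °C to rt
Reagents that add atoms: chloromethyl methyl ether, COCCl
Why: Threefold Williamson-type O-alkylation, in which the hard and highly reactive chloromethyl ether alkylates the phloroglucinol anion at oxygen rather than carbon and installs acetals that withstand base and organolithium reagents and later direct metalation.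

Step 2
Reactants: 2 1,3,5-tris(methoxymethoxy)benzene
Product: 3 2,4-dibromo-1,3,5-tris(methoxymethoxy)benzene
Conditions: NBS (2.0 equiv), MeCN, −20 to 0 °C, dark
Reagents that add atoms: N-bromosuccinimide, O=C1CCC(=O)N1Br
Why: Electrophilic aromatic bromination, in which every ring C–H is activated by three alkoxy groups and each bromine lowers the reactivity and crowds the ring, so that two equivalents of NBS at low temperature should stop at the dibromide while the neutral medium spares the acetals.

Step 3
Reactants: 3 2,4-dibromo-1,3,5-tris(methoxymethoxy)benzene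
Product: 4 2,4-dimethoxy-1,3,5-tris(methoxymethoxy)benzene
Conditions: NaOMe (5.4 M in MeOH, 10 equiv), CuBr (0.3 equiv), DMF, 110 °C, argon, sealed vessel
Reagents that add atoms: sodium methoxide, C[O-].[Na+]
Why: Copper-catalysed Ullmann-type C–O coupling with methoxide, well established for aryl bromides flanked by oxygen substituents on phloroglucinol-derived rings, should replace both bromines, and the MOM acetals are inert to alkoxide.

Step 4
Reactants: 4 2,4-dimethoxy-1,3,5-tris(methoxymethoxy)benzene
Product: 6 2-iodo-4,6-dimethoxy-1,3,5-tris(methoxymethoxy)benzene, via ring A aryllithium 5 (not isolated)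
Conditions: n-BuLi (1.2 equiv), THF, 0 °C; then I2 (1.3 equiv), THF, −78 °C to rt
Reagents that add atoms: iodine, [I][I]; n-butyllithium, [Li]CCCC (lithium of 5 only)
Why: Directed ortho-metalation, in which the only ring C–H lies between two chelating OMOM groups, so that n-BuLi removes it cleanly and iodine traps aryllithium 5 at the future C4a without exposing the pentaoxygenated ring to an oxidising electrophile.

Step 5
Reactants: 7 2-methoxyhydroquinone (2-methoxybenzene-1,4-diol)
Product: 8 1,4-bis(benzyloxy)-2-methoxybenzene
Conditions: BnBr (2.3 equiv), K2CO3 (3 equiv), DMF, rt to 50 °C, argon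
Reagents that add atoms: benzyl bromide, BrCc1ccccc1
Why: Double Williamson ether synthesis with a reactive benzylic halide, run under argon because the hydroquinone anion is readily oxidised by air.

Step 6
Reactants: 8 1,4-bis(benzyloxy)-2-methoxybenzene
Product: 9 1,4-bis(benzyloxy)-2-iodo-5-methoxybenzene
Conditions: NIS (1.05 equiv), CF3CO2H (10 mol %), MeCN, 0 °C to rt, dark
Reagents that add atoms: N-iodosuccinimide, O=C1CCC(=O)N1I
Why: Electrophilic aromatic iodination goes to the carbon para to OMe and ortho to one OBn, the usual site for 1,2,4-trialkoxybenzenes, because the position between two alkoxy groups is crowded and the remaining one is activated by a single oxygen only.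

Step 7
Reactants: 9 1,4-bis(benzyloxy)-2-iodo-5-methoxybenzene; 10 trimethylsilylacetylene
Product: 11 {[2,5-bis(benzyloxy)-4-methoxyphenyl]ethynyl}trimethylsilane
Conditions: 10 (1.5 equiv), PdCl2(PPh3)2 (2 mol %), CuI (4 mol %), Et3N/THF, 40 °C, argon
Reagents that add atoms: none
Why: Sonogashira coupling, in which the aryl iodide undergoes oxidative addition under mild conditions despite the donor substituents and the silyl cap restricts the acetylene to a single coupling.

Step 8
Reactants: 11 {[2,5-bis(benzyloxy)-4-methoxyphenyl]ethynyl}trimethylsilane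
Product: 12 1,4-bis(benzyloxy)-2-ethynyl-5-methoxybenzene
Conditions: K2CO3 (0.2 equiv), MeOH/THF, rt
Reagents that add atoms: none
Why: Carbonate-catalysed methanolysis of the C(sp)–Si bond (protodesilylation) is selective for the alkynylsilane and leaves benzyl and methyl ethers untouched.

Step 9
Reactants: 6 2-iodo-4,6-dimethoxy-1,3,5-tris(methoxymethoxy)benzene; 12 1,4-bis(benzyloxy)-2-ethynyl-5-methoxybenzene; 13 carbon monoxide
Product: 14 3-[2,5-bis(benzyloxy)-4-methoxyphenyl]-1-[3,5-dimethoxy-2,4,6-tris(methoxymethoxy)phenyl]prop-2-yn-1-one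
Conditions: Pd(OAc)2 (5 mol %), di(1-adamantyl)-n-butylphosphine (12 mol %), CuI (2 mol %), Et3N (3 equiv), toluene, CO (10 bar), 60 °C; solution saturated with CO first, then 12 (1.2 equiv) pumped in slowly
Reagents that add atoms: none
Why: Zerovalent palladium inserts into the C–I bond of 6, CO binds and the electron-rich aryl group migrates onto it to give an aroyl-palladium iodide, the copper acetylide formed from 12, CuI and Et3N hands over the alkynyl group, and reductive elimination releases ynone 14, so that C4a–C4 and C4–C3 are made in one catalytic cycle with the CO carbon as C4. The closest known reaction type is the carbonylative Sonogashira coupling of ortho-alkoxy aryl iodides with arylacetylenes, an established entry to flavone precursors. No ring closes and no stereocentre is created, because all five phenol oxygens are masked and the tertiary amine cannot add to the ynone. The selectivity needed is CO insertion ahead of direct alkynylation: the two ortho OMOM groups slow transmetalation at the crowded aryl-palladium stage while migration onto CO relieves that crowding, and CO pressure, the bulky donor phosphine, the low CuI loading and the slow feed of 12 all push in the same direction. Regiochemistry is not in question, since iodine sits on the only free carbon of ring A and the mirror plane through C4a and C7 makes both flanks identical.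

Step 10
Reactants: 14 3-[2,5-bis(benzyloxy)-4-methoxyphenyl]-1-[3,5-dimethoxy-2,4,6-tris(methoxymethoxy)phenyl]prop-2-yn-1-one
Product: 16 2-[2,5-bis(benzyloxy)-4-methoxyphenyl]-5,7-dihydroxy-6,8-dimethoxy-4H-chromen-4-one, via trihydroxy ynone 15 (not isolated)
Conditions: HCl (1.25 M in MeOH), THF, 50 °C, argon
Reagents that add atoms: none
Why: Acetal methanolysis frees the three ring A phenols, and under the same Brønsted acid either of the two equivalent ortho hydroxyls of 15 adds to C2 of the protonated ynone in a 6-endo-dig oxa-Michael cyclisation, C2 being the carbon that both the carbonyl group and the donor ring B make electrophilic, while the inert benzyl ethers keep the C2' oxygen out of play.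

Step 11
Reactants: 16 2-[2,5-bis(benzyloxy)-4-methoxyphenyl]-5,7-dihydroxy-6,8-dimethoxy-4H-chromen-4-one
Product: 17 2-(2,5-dihydroxy-4-methoxyphenyl)-5,7-dihydroxy-6,8-dimethoxy-4H-chromen-4-one (target)
Conditions: H2 (1 atm), Pd/C (10 wt %), THF/MeOH, rt; filtration and concentration under argon
Reagents that add atoms: none
Why: Catalytic hydrogenolysis cleaves the two O-benzyl bonds under neutral, reducing conditions that suit the air-sensitive 2',5'-hydroquinone and normally leave the conjugated, chelated flavone C2–C3 double bond and the aryl methyl ethers untouched.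

Compound list
1 | phloroglucinol (benzene-1,3,5-triol) | Oc1cc(O)cc(O)c1 | starting material
2 | 1,3,5-tris(methoxymethoxy)benzene | COCOc1cc(OCOC)cc(OCOC)c1 | intermediate
3 | 2,4-dibromo-1,3,5-tris(methoxymethoxy)benzene | COCOc1cc(OCOC)c(Br)c(OCOC)c1Br | intermediate
4 | 2,4-dimethoxy-1,3,5-tris(methoxymethoxy)benzene | COCOc1cc(OCOC)c(OC)c(OCOC)c1OC | intermediate
5 | [3,5-dimethoxy-2,4,6-tris(methoxymethoxy)phenyl]lithium (not isolated) | [Li]c1c(OCOC)c(OC)c(OCOC)c(OC)c1OCOC | intermediate
6 | 2-iodo-4,6-dimethoxy-1,3,5-tris(methoxymethoxy)benzene | COCOc1c(OC)c(OCOC)c(OC)c(OCOC)c1I | intermediate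
7 | 2-methoxyhydroquinone | COc1cc(O)ccc1O | starting material
8 | 1,4-bis(benzyloxy)-2-methoxybenzene | COc1cc(OCc2ccccc2)ccc1OCc1ccccc1 | intermediate
9 | 1,4-bis(benzyloxy)-2-iodo-5-methoxybenzene | COc1cc(OCc2ccccc2)c(I)cc1OCc1ccccc1 | intermediate
10 | trimethylsilylacetylene | C#C[Si](C)(C)C | starting material
11 | {[2,5-bis(benzyloxy)-4-methoxyphenyl]ethynyl}trimethylsilane | COc1cc(OCc2ccccc2)c(C#C[Si](C)(C)C)cc1OCc1ccccc1 | intermediate
12 | 1,4-bis(benzyloxy)-2-ethynyl-5-methoxybenzene | C#Cc1cc(OCc2ccccc2)c(OC)cc1OCc1ccccc1 | intermediate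
13 | carbon monoxide | [C-]#[O+] | starting material
14 | 3-[2,5-bis(benzyloxy)-4-methoxyphenyl]-1-[3,5-dimethoxy-2,4,6-tris(methoxymethoxy)phenyl]prop-2-yn-1-one | COCOc1c(OC)c(OCOC)c(OC)c(OCOC)c1C(=O)C#Cc1cc(OCc2ccccc2)c(OC)cc1OCc1ccccc1 | intermediate
15 | 3-[2,5-bis(benzyloxy)-4-methoxyphenyl]-1-(2,4,6-trihydroxy-3,5-dimethoxyphenyl)prop-2-yn-1-one (not isolated) | COc1c(O)c(OC)c(O)c(C(=O)C#Cc2cc(OCc3ccccc3)c(OC)cc2OCc2ccccc2)c1O | intermediate
16 | 2-[2,5-bis(benzyloxy)-4-methoxyphenyl]-5,7-dihydroxy-6,8-dimethoxy-4H-chromen-4-one | COc1cc(OCc2ccccc2)c(-c2cc(=O)c3c(O)c(OC)c(O)c(OC)c3o2)cc1OCc1ccccc1 | intermediate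
17 | 2-(2,5-dihydroxy-4-methoxyphenyl)-5,7-dihydroxy-6,8-dimethoxy-4H-chromen-4-one (5,7,2',5'-tetrahydroxy-6,8,4'-trimethoxyflavone) | COc1cc(O)c(-c2cc(=O)c3c(O)c(OC)c(O)c(OC)c3o2)cc1O | target

Total step count: 11. Longest linear sequence: 7 steps (steps 1–4 then 9–11; the ring B branch, steps 5–8 then 9–11, is equally long).

Steps most likely to fail

1. Step 9. Three processes could erode the coupling:
   - alkynyl transfer to the aryl-palladium species before CO has inserted
   - reductive loss of iodine
   - oxidative dimerisation of the alkyne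

   The fallback builds the same two bonds without CO gas. It sets out from 4 and 12 and comes back at 14. Aryllithium 5, generated from 4 as in step 4, is quenched with DMF to give 3,5-dimethoxy-2,4,6-tris(methoxymethoxy)benzaldehyde F1. Alkyne 12 is deprotonated with n-BuLi (THF, −78 °C) to the lithium acetylide F2. This slim nucleophile adds to the hindered aldehyde to give the racemic propargylic alcohol 3-[2,5-bis(benzyloxy)-4-methoxyphenyl]-1-[3,5-dimethoxy-2,4,6-tris(methoxymethoxy)phenyl]prop-2-yn-1-ol F3. MnO2 (CH2Cl2, rt) oxidises this benzylic and propargylic alcohol to ynone 14.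

2. Step 3. Bromine could be lost reductively through hydride transfer from methoxide at copper, or the exchange could stall after the first substitution at these doubly flanked positions. The fallback introduces each oxygen through boron. It sets out from 2, skips steps 2 and 3, and comes back at 4.
   - n-BuLi (THF, 0 °C) lithiates between two OMOM groups to give [2,4,6-tris(methoxymethoxy)phenyl]lithium F4.
   - B(OMe)3 traps it as lithium trimethoxy[2,4,6-tris(methoxymethoxy)phenyl]borate F5.
   - 30% H2O2 (0 °C to rt) oxidises this in the same flask to 2,4,6-tris(methoxymethoxy)phenol F6.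
   - MeI/K2CO3 (acetone) gives 2-methoxy-1,3,5-tris(methoxymethoxy)benzene F7.
   - The same sequence is repeated through [3-methoxy-2,4,6-tris(methoxymethoxy)phenyl]lithium F8 and lithium trimethoxy[3-methoxy-2,4,6-tris(methoxymethoxy)phenyl]borate F9, giving 3-methoxy-2,4,6-tris(methoxymethoxy)phenol F10.
   - Methylation of F10 gives 4.

3. Step 10. Closure could occur at the alpha carbon C3 in the 5-exo mode, or the reaction could stall at partly deprotected or solvent-adduct stages. The fallback fixes the site of attack with an amine relay. It sets out from 14 and comes back at 16. Et2NH (EtOH, 50 °C) adds to C2 in an aza-Michael reaction to give the enaminone (E)-3-[2,5-bis(benzyloxy)-4-methoxyphenyl]-3-(diethylamino)-1-[3,5-dimethoxy-2,4,6-tris(methoxymethoxy)phenyl]prop-2-en-1-one F11. Its double-bond geometry is of no consequence. Methanolic HCl (50 °C) then removes the acetals to give the trihydroxy enaminone F12, which is not isolated. An ortho hydroxyl displaces the amine at C2 by addition–elimination and delivers 16.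

Further compounds
F1 | step 9 | 3,5-dimethoxy-2,4,6-tris(methoxymethoxy)benzaldehyde | COCOc1c(OC)c(OCOC)c(OC)c(OCOC)c1C=O
F2 | step 9 | {[2,5-bis(benzyloxy)-4-methoxyphenyl]ethynyl}lithium | [Li]C#Cc1cc(OCc2ccccc2)c(OC)cc1OCc1ccccc1
F3 | step 9 | 3-[2,5-bis(benzyloxy)-4-methoxyphenyl]-1-[3,5-dimethoxy-2,4,6-tris(methoxymethoxy)phenyl]prop-2-yn-1-ol (racemic) | COCOc1c(OC)c(OCOC)c(OC)c(OCOC)c1C(O)C#Cc1cc(OCc2ccccc2)c(OC)cc1OCc1ccccc1
F4 | step 3 | [2,4,6-tris(methoxymethoxy)phenyl]lithium | [Li]c1c(OCOC)cc(OCOC)cc1OCOC
F5 | step 3 | lithium trimethoxy[2,4,6-tris(methoxymethoxy)phenyl]borate | [Li+].CO[B-](OC)(OC)c1c(OCOC)cc(OCOC)cc1OCOC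
F6 | step 3 | 2,4,6-tris(methoxymethoxy)phenol | COCOc1cc(OCOC)c(O)c(OCOC)c1
F7 | step 3 | 2-methoxy-1,3,5-tris(methoxymethoxy)benzene | COCOc1cc(OCOC)c(OC)c(OCOC)c1
F8 | step 3 | [3-methoxy-2,4,6-tris(methoxymethoxy)phenyl]lithium | [Li]c1c(OCOC)cc(OCOC)c(OC)c1OCOC
F9 | step 3 | lithium trimethoxy[3-methoxy-2,4,6-tris(methoxymethoxy)phenyl]borate | [Li+].CO[B-](OC)(OC)c1c(OCOC)cc(OCOC)c(OC)c1OCOC
F10 | step 3 | 3-methoxy-2,4,6-tris(methoxymethoxy)phenol | COCOc1cc(OCOC)c(OC)c(OCOC)c1O
F11 | step 10 | (E)-3-[2,5-bis(benzyloxy)-4-methoxyphenyl]-3-(diethylamino)-1-[3,5-dimethoxy-2,4,6-tris(methoxymethoxy)phenyl]prop-2-en-1-one | COCOc1c(OC)c(OCOC)c(OC)c(OCOC)c1C(=O)/C=C(/N(CC)CC)c1cc(OCc2ccccc2)c(OC)cc1OCc1ccccc1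
F12 | step 10 | (E)-3-[2,5-bis(benzyloxy)-4-methoxyphenyl]-3-(diethylamino)-1-(2,4,6-trihydroxy-3,5-dimethoxyphenyl)prop-2-en-1-one | COc1c(O)c(OC)c(O)c(C(=O)/C=C(/N(CC)CC)c2cc(OCc3ccccc3)c(OC)cc2OCc2ccccc2)c1O
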